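**Assumption:** positions are labelled with guaiane numbering (C1 ring-fusion CH, C3 C=O, C4(Me)=C5, C7 side-chain carbon, C8 O-bearing carbon, C10 CHMe); the target is (1R,7S,8R,10S) with a (Z)-angelate.

## Retrosynthetic overview

1. Torilin ⇒ 8,11-diol 12 by late O-angeloylation and O-acetylation; C1 is set by γ-epimerisation of the enone, and C10 by face-selective hydrogenation of a guaia-1(10),4-dien-3-one.
2. The dienone ⇒ acyclic allenyne 9 by a Rh(I) allenic Pauson–Khand [2+2+1] cycloaddition; the cyclopentenone and the seven-membered ring form together in this one step.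
3. Allenyne 9 ⇒ terminal epoxide 6 + a propargyl ether acetylide, followed by Cu-catalysed SN2′ methylation (allene and C10 methyl).
4. Epoxide 6 ⇒ triol 4 ⇒ trans-α-butynyl-β-hydroxy-γ-butyrolactone 3; C8 is bought in (S)-3-hydroxy-γ-butyrolactone and C7 is set by dianion alkylation anti to it.

## Route

**Step 1**
Reactants: 1, (S)-3-hydroxy-γ-butyrolactone; 2, 1-bromobut-2-yne
Product: 3, (3S,4S)-3-(but-2-yn-1-yl)-4-hydroxyoxolan-2-one (3,4-trans)
Conditions: LDA (2.2 equiv), THF, −78 °C; DMPU, then 2, −78 → −40 °C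
Reagents that add atoms: 1-bromobut-2-yne, CC#CCBr
Why: Fráter–Seebach-type alkylation of the alkoxide–enolate dianion of a cyclic β-hydroxy ester; the electrophile enters anti to the C4–OLi, so the purchased C8 centre sets C7 (trans lactone).

**Step 2**
Reactants: 3
Product: 4, (2S,3S)-3-(2-hydroxypropan-2-yl)hept-5-yne-1,2-diol
Conditions: MeMgBr (5 equiv), THF, 0 °C → rt; aq. NH4Cl
Reagents that add atoms: methylmagnesium bromide, C[Mg]Br (two CH3)
Why: double Grignard addition to the lactone carbonyl gives the C11 tertiary carbinol and frees the primary C9–OH; no stereocentre is touched.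

**Step 3**
Reactants: 4
Product: 5, (2S,3S)-2-hydroxy-3-(2-hydroxypropan-2-yl)hept-5-yn-1-yl 4-methylbenzenesulfonate
Conditions: TsCl (1.05 equiv), Et3N, Bu2SnO (2 mol %), CH2Cl2, 0 °C
Reagents that add atoms: tosyl chloride, Cc1ccc(cc1)S(Cl)(=O)=O
Why: stannylene-catalysed sulfonylation is selective for the primary hydroxyl of the 1,2-diol; cold, weakly basic conditions avoid premature cyclisation.

**Step 4**
Reactants: 5
Product: 6, trimethyl({(3S)-2-methyl-3-[(2S)-oxiran-2-yl]hept-5-yn-2-yl}oxy)silane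
Conditions: TMS-imidazole (2.5 equiv), CH2Cl2, rt; then K2CO3, MeOH, 0 °C
Reagents that add atoms: N-(trimethylsilyl)imidazole, C[Si](C)(C)n1ccnc1 (one TMS retained)
Why: silylation masks the tertiary C11–OH so it cannot attack C9 (5-exo); methanolysis of the less hindered secondary TMS ether and intramolecular Williamson closure give the epoxide with retention at C8 (the C8–O bond is never broken).

**Step 5**
Reactants: 6; 7, 3-methoxyprop-1-yne
Product: 8, (5R,6S)-1-methoxy-6-[2-(trimethylsilyloxy)propan-2-yl]deca-2,8-diyn-5-ol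
Conditions: 7, n-BuLi, THF, −78 °C; BF3·OEt2; then 6, −78 °C
Reagents that add atoms: 3-methoxyprop-1-yne, COCC#C
Why: Yamaguchi–Hirao alkynylation; the alkynyl nucleophile opens the terminal epoxide at the unsubstituted CH2 (C9) and leaves C8 untouched.

**Step 6**
Reactants: 8
Product: 9, (5R,6S)-3-methyl-5-(trimethylsilyloxy)-6-[2-(trimethylsilyloxy)propan-2-yl]deca-1,2-dien-8-yne
Conditions: MeMgBr (3.5 equiv), CuBr·SMe2 (10 mol %), THF/Et2O, −20 → 0 °C; then TMSCl, Et3N (one pot)
Reagents that add atoms: methylmagnesium bromide, C[Mg]Br (CH3); chlorotrimethylsilane, C[Si](C)(C)Cl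
Why: Cu-catalysed SN2′ displacement of the propargylic methyl ether gives the 1,1-disubstituted allene and installs the future C10 methyl; the magnesium alkoxide at C8 is capped in situ as its TMS ether.

**Step 7**
Reactants: 9
Product: 10, (5S,6R)-3,8-dimethyl-6-(trimethylsilyloxy)-5-[2-(trimethylsilyloxy)propan-2-yl]-4,5,6,7-tetrahydroazulen-2(1H)-one (8,11-bis-OTMS guaia-1(10),4-dien-3-one)
Conditions: [Rh(CO)2Cl]2 (5 mol %), CO (1 atm), toluene, 90 °C
Reagents that add atoms: carbon monoxide, [C-]#[O+]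
Why: Rh(I)-catalysed allenic Pauson–Khand [2+2+1] cycloaddition; Rh engages the alkyne and the distal allene π-bond, forming the cyclopentenone and the seven-membered ring at once with no new stereocentre.

**Step 8**
Reactants: 10
Product: 11, (5S,6R,8S,8aS)-3,8-dimethyl-6-(trimethylsilyloxy)-5-[2-(trimethylsilyloxy)propan-2-yl]-4,5,6,7,8,8a-hexahydroazulen-2(1H)-one (10α-H; initially mainly 1α-H)
Conditions: H2 (1–3 atm), 10% Pd/C, EtOAc, rt
Reagents that add atoms: none
Why: hydrogenation of the distal γ,δ-alkene of the linear dienone leaves the tetrasubstituted enone; H2 adds to the α-face, anti to the β-oriented C8–OTMS and C7 side chain, so the C10 methyl ends up β (10S).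

**Step 9**
Reactants: 11
Product: 12, (5S,6R,8S,8aR)-6-hydroxy-5-(2-hydroxypropan-2-yl)-3,8-dimethyl-4,5,6,7,8,8a-hexahydroazulen-2(1H)-one
Conditions: NaOMe (0.3 equiv), MeOH, rt; aq. NH4Cl
Reagents that add atoms: none
Why: methoxide cleaves both TMS ethers and equilibrates C1 through the extended (γ) dienolate to the 1β-H epimer, in which C2 and the C10 methyl are trans on the seven-membered ring (the natural configuration, expected to be the more stable).

**Step 10**
Reactants: 12; 13, angelic acid
Product: 14, (5S,6R,8S,8aR)-5-(2-hydroxypropan-2-yl)-3,8-dimethyl-2-oxo-1,2,4,5,6,7,8,8a-octahydroazulen-6-yl (Z)-2-methylbut-2-enoate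
Conditions: 13, 2,4,6-trichlorobenzoyl chloride, Et3N, toluene, rt; then 12, 80 °C (no DMAP)
Reagents that add atoms: angelic acid, C/C=C(/C)C(=O)O
Why: Yamaguchi mixed-anhydride esterification without DMAP avoids angelate-to-tiglate isomerisation; only the secondary C8–OH reacts, the tertiary C11–OH being too hindered.

**Step 11**
Reactants: 14
Product: 15, torilin
Conditions: Ac2O, Sc(OTf)3 (2 mol %), MeCN, −20 °C
Reagents that add atoms: acetic anhydride, CC(=O)OC(C)=O
Why: Lewis-acid-catalysed acetylation acylates the tertiary alcohol at low temperature without elimination or touching the enone and angelate.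

## Compound list

1 | (S)-3-hydroxy-γ-butyrolactone [(4S)-4-hydroxyoxolan-2-one] | O=C1C[C@H](O)CO1 | starting material
2 | 1-bromobut-2-yne | CC#CCBr | starting material
3 | (3S,4S)-3-(but-2-yn-1-yl)-4-hydroxyoxolan-2-one | CC#CC[C@H]1[C@H](O)COC1=O | intermediate
4 | (2S,3S)-3-(2-hydroxypropan-2-yl)hept-5-yne-1,2-diol | CC#CC[C@@H]([C@H](O)CO)C(C)(C)O | intermediate
5 | (2S,3S)-2-hydroxy-3-(2-hydroxypropan-2-yl)hept-5-yn-1-yl tosylate | CC#CC[C@@H]([C@H](O)COS(=O)(=O)c1ccc(C)cc1)C(C)(C)O | intermediate
6 | trimethyl({(3S)-2-methyl-3-[(2S)-oxiran-2-yl]hept-5-yn-2-yl}oxy)silane | CC#CC[C@@H]([C@H]1CO1)C(C)(C)O[Si](C)(C)C | intermediate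
7 | 3-methoxyprop-1-yne | COCC#C | starting material
8 | (5R,6S)-1-methoxy-6-[2-(trimethylsilyloxy)propan-2-yl]deca-2,8-diyn-5-ol | CC#CC[C@@H]([C@H](O)CC#CCOC)C(C)(C)O[Si](C)(C)C | intermediate
9 | (5R,6S)-3-methyl-5-(trimethylsilyloxy)-6-[2-(trimethylsilyloxy)propan-2-yl]deca-1,2-dien-8-yne | CC#CC[C@@H]([C@H](O[Si](C)(C)C)CC(C)=C=C)C(C)(C)O[Si](C)(C)C | intermediate
10 | (5S,6R)-3,8-dimethyl-6-(trimethylsilyloxy)-5-[2-(trimethylsilyloxy)propan-2-yl]-4,5,6,7-tetrahydroazulen-2(1H)-one | C[Si](C)(C)O[C@@H]1CC(C)=C2CC(=O)C(C)=C2C[C@@H]1C(C)(C)O[Si](C)(C)C | intermediate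
11 | (5S,6R,8S,8aS)-3,8-dimethyl-6-(trimethylsilyloxy)-5-[2-(trimethylsilyloxy)propan-2-yl]-4,5,6,7,8,8a-hexahydroazulen-2(1H)-one | C[Si](C)(C)O[C@@H]1C[C@H](C)[C@@H]2CC(=O)C(C)=C2C[C@@H]1C(C)(C)O[Si](C)(C)C | intermediate
12 | (5S,6R,8S,8aR)-6-hydroxy-5-(2-hydroxypropan-2-yl)-3,8-dimethyl-4,5,6,7,8,8a-hexahydroazulen-2(1H)-one | O[C@@H]1C[C@H](C)[C@H]2CC(=O)C(C)=C2C[C@@H]1C(C)(C)O | intermediate
13 | angelic acid [(Z)-2-methylbut-2-enoic acid] | C/C=C(/C)C(=O)O | starting material
14 | (5S,6R,8S,8aR)-5-(2-hydroxypropan-2-yl)-3,8-dimethyl-2-oxo-1,2,4,5,6,7,8,8a-octahydroazulen-6-yl (Z)-2-methylbut-2-enoate | C/C=C(/C)C(=O)O[C@@H]1C[C@H](C)[C@H]2CC(=O)C(C)=C2C[C@@H]1C(C)(C)O | intermediate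
15 | torilin | C/C=C(/C)C(=O)O[C@@H]1C[C@H](C)[C@H]2CC(=O)C(C)=C2C[C@@H]1C(C)(C)OC(C)=O | target

## Summary

Total steps: 11. Longest linear sequence: 11 (from 1).

Steps most likely to fail:

1. **Step 8 (face- and chemoselectivity of the C1=C10 hydrogenation, which sets C10).** Fallback: fix C10 before ring formation. Open epoxide 6 with an acetate enolate to the γ-lactone, methylate its enolate trans to the C8 substituent, convert the lactone to the vinyl group (DIBAL, then Ph3P=CH2), and close both rings with an enyne Pauson–Khand reaction, so no C1=C10 alkene has to be reduced.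
2. **Step 9 (C1 relies on the thermodynamic preference for 1β-H, which is argued but not proven).** Fallback: make C1 the enone β-carbon instead. Use a terminal alkyne on the C10 arm and a 1,3-disubstituted allene on the C7 arm in the allenic Pauson–Khand reaction, deliver H-1 to the β-face intramolecularly from a C8–O–SiMe2H tether (or by OH-directed hydrogenation), then isomerise the exocyclic alkene into the C4=C5 position.
3. **Step 10 (acylating a hindered secondary alcohol with angelic acid without Z→E isomerisation).** Fallback: build the angelate on the substrate. Esterify C8–OH with 2-[bis(2,2,2-trifluoroethoxy)phosphoryl]propanoic acid, then run a Z-selective Still–Gennari olefination with acetaldehyde.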